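**Plan**

- Retrosynthesis: the three phenols are masked as MOM ethers, the O1–C2 ether bond of ring C is cut (Mitsunobu), and then C3–C4 together with the lactol O1–C2 bond is cut in a [4+2] sense.
- Enabling feature: in ring C the atoms O1–C8a–C4a–C4 are an ortho-quinone methide of ring A (the heterodiene), and C2–C3 is the carbonyl and α-carbon of an arylacetaldehyde that already carries ring B on C3.
- Forward: rings A and B both come from resorcinol through 2-prenyl-1,3-bis(MOM)benzene 5 and its ortho-formyl derivative 7, made by a single directed lithiation. Methylenation, hydroboration–oxidation and Dess–Martin oxidation take 7 to arylacetaldehyde 11; adjustment of the oxygens, reduction and sulfinate substitution take 7 to sulfone 16.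
- Ring C arises in step 11 as a chroman-2-ol (C3–C4, then O1–C2), is opened by NaBH4 in the same flask, and is reclosed at O1–C2 in step 12; step 13 frees the phenols.
- Stereochemistry: the only stereocenter, C3 (R), is set in step 11 by the (R)-diarylprolinol silyl ether enamine. It is kept because the lactol is reduced at once and no later step touches C3.

Key step: step 11

Abbreviations: MOM = methoxymethyl; prenyl = 3-methylbut-2-en-1-yl; DMP = Dess–Martin periodinane; 9-BBN = 9-borabicyclo[3.3.1]nonane.

Assumption: the shielding model known for (S)-diarylprolinol silyl ethers (electrophile on the Si face of the enamine α-carbon) is taken to hold for the quinone methide. With the priorities C2 > aryl > C4 at C3, that face would give 3S, so the (R)-catalyst is chosen for 3R.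

**Route**

Step 1
Reactants: 1 resorcinol
Product: 2 1,3-bis(methoxymethoxy)benzene
Conditions: NaH (2.4 equiv), MOMCl (2.4 equiv), DMF, 0 °C → rt
Reagents that add atoms: chloromethyl methyl ether (MOMCl), COCCl
Why: Williamson-type O-alkylation of both phenoxides gives the bis-acetal, which protects the oxygens and supplies the directing groups for the lithiations that follow.

Step 2
Reactants: 2 1,3-bis(methoxymethoxy)benzene; 3 prenyl bromide
Product: 5 1,3-bis(methoxymethoxy)-2-prenylbenzene, via aryllithium 4 (not isolated)
Conditions: n-BuLi, THF, 0 °C → rt; CuI (10 mol %), 3, −78 °C → rt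
Reagents that add atoms: none
Why: Directed ortho-metalation occurs at the carbon flanked by both OMOM groups, and copper-catalysed SN2 allylation of the aryllithium with the primary allylic bromide should give the linear prenyl arene.

Step 3
Reactants: 5 1,3-bis(methoxymethoxy)-2-prenylbenzene
Product: 7 2,4-bis(methoxymethoxy)-3-prenylbenzaldehyde, via aryllithium 6 (not isolated)
Conditions: n-BuLi, TMEDA, THF, 0 °C; DMF, −78 °C → rt; H2O
Reagents that add atoms: N,N-dimethylformamide (DMF), CN(C)C=O
Why: Directed ortho-metalation next to an OMOM group (the two open ortho positions are equivalent) and formylation of the aryllithium with DMF (Bouveault-type) should give the aldehyde from which both halves of the target are drawn.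

Step 4
Reactants: 7 2,4-bis(methoxymethoxy)-3-prenylbenzaldehyde
Product: 8 1-ethenyl-2,4-bis(methoxymethoxy)-3-prenylbenzene
Conditions: Ph3PCH3Br, KOt-Bu, THF, 0 °C → rt
Reagents that add atoms: methyltriphenylphosphonium bromide, C[P+](c1ccccc1)(c1ccccc1)c1ccccc1.[Br-]
Why: Wittig methylenation of the aromatic aldehyde with the non-stabilised ylide should give the styrene under basic conditions that leave the MOM acetals and the prenyl group untouched.

Step 5
Reactants: 8 1-ethenyl-2,4-bis(methoxymethoxy)-3-prenylbenzene
Product: 10 2-[2,4-bis(methoxymethoxy)-3-prenylphenyl]ethan-1-ol, via alkylborane 9 (not isolated)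
Conditions: 9-BBN (1.2 equiv), THF, 0 °C → rt; NaOH (3 M aq), H2O2 (30% aq), 0 °C → rt
Reagents that add atoms: hydrogen peroxide, OO
Why: Brown hydroboration–oxidation with the bulky dialkylborane 9-BBN should place boron on the terminal carbon of the vinyl group and spare the far less reactive trisubstituted prenyl alkene, and alkaline peroxide then converts the C–B bond into the primary alcohol without any acidic step.

Step 6
Reactants: 10 2-[2,4-bis(methoxymethoxy)-3-prenylphenyl]ethan-1-ol
Product: 11 2-[2,4-bis(methoxymethoxy)-3-prenylphenyl]acetaldehyde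
Conditions: DMP, CH2Cl2, 0 °C → rt; used at once
Reagents that add atoms: none
Why: Dess–Martin oxidation takes the primary alcohol to the aldehyde under near-neutral conditions that should leave the MOM acetals and the trisubstituted alkene untouched.

Step 7
Reactants: 7 2,4-bis(methoxymethoxy)-3-prenylbenzaldehyde
Product: 12 2,4-dihydroxy-3-prenylbenzaldehyde
Conditions: HCl (3 M aq), MeOH, 40 °C, short reaction time
Reagents that add atoms: none
Why: Acid-catalysed acetal exchange with methanol removes both MOM groups, and the mild conditions are the ones commonly used for MOM ethers of ortho-prenyl phenols, so cyclization of the prenyl group should not compete.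

Step 8
Reactants: 12 2,4-dihydroxy-3-prenylbenzaldehyde
Product: 13 2-hydroxy-4-(methoxymethoxy)-3-prenylbenzaldehyde
Conditions: MOMCl (1.05 equiv), K2CO3, acetone, 0 °C → rt
Reagents that add atoms: chloromethyl methyl ether (MOMCl), COCCl
Why: Selective O-alkylation is expected at the 4-OH because the 2-OH is held in a hydrogen bond to the formyl group and is flanked by the prenyl group; this differentiates the two oxygens that were equivalent in 5.

Step 9
Reactants: 13 2-hydroxy-4-(methoxymethoxy)-3-prenylbenzaldehyde
Product: 14 6-(hydroxymethyl)-3-(methoxymethoxy)-2-prenylphenol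
Conditions: NaBH4, THF/MeOH, 0 °C; pH 7 buffer work-up
Reagents that add atoms: none
Why: Borohydride reduction of the salicylaldehyde gives the salicyl alcohol, and the neutral work-up avoids premature ionization of this activated benzylic alcohol.

Step 10
Reactants: 14 6-(hydroxymethyl)-3-(methoxymethoxy)-2-prenylphenol; 15 sodium p-toluenesulfinate
Product: 16 3-(methoxymethoxy)-2-prenyl-6-[(4-methylbenzenesulfonyl)methyl]phenol
Conditions: 15 (3 equiv), AcOH/H2O, rt → 40 °C
Reagents that add atoms: none
Why: SN1-type substitution is expected because the benzylic alcohol, activated by the ortho-OH and the para-OMOM, ionizes in weak acid to the protonated quinone methide, which the excess sulfinate captures at sulfur to give the sulfone.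

Step 11
Reactants: 16 3-(methoxymethoxy)-2-prenyl-6-[(4-methylbenzenesulfonyl)methyl]phenol; 11 2-[2,4-bis(methoxymethoxy)-3-prenylphenyl]acetaldehyde
Product: 20 6-[(2R)-2-[2,4-bis(methoxymethoxy)-3-prenylphenyl]-3-hydroxypropyl]-3-(methoxymethoxy)-2-prenylphenol, via ortho-quinone methide 17 (not isolated), via E-enamine 18 (not isolated), via lactol 19 (not isolated)
Conditions: 11 (1.5 equiv), (R)-2-[diphenyl(trimethylsilyloxy)methyl]pyrrolidine (20 mol %), Na2CO3 (1.5 equiv), CH2Cl2, 0 °C; then MeOH, NaBH4, 0 °C
Reagents that add atoms: none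
Why: Na2CO3 deprotonates the phenol of 16 and expels p-toluenesulfinate to release ortho-quinone methide 17 slowly while 11 condenses with the catalyst to E-enamine 18; the enamine α-carbon adds to the exocyclic methylene of 17 (C3–C4, ring A rearomatizes), the iminium is hydrolysed, the phenoxide closes onto the aldehyde carbon (O1–C2) to give lactol 19, and NaBH4 reduces 19 in the same flask to diol 20. The closest known reaction type is the secondary-amine-catalysed Michael addition and hemiacetalization of aldehydes with ortho-quinone methides generated in situ from 2-(sulfonylmethyl)phenols, a stepwise formal inverse-electron-demand oxa-[4+2]. Ring C closes by 6-exo-trig hemiacetalization of the C8a oxygen onto the C2 carbonyl. C3 is set by the catalyst: the diphenyl(trimethylsilyloxy)methyl group of the (R)-pyrrolidine covers the Si face of the anti E-enamine, so the methide should add to the Re face of the α-carbon and give 3R, while C2 of the lactol is an anomeric mixture of no consequence because it becomes CH2. The step needs C-alkylation of the enamine at the methide carbon instead of self-condensation of either partner, and it must avoid epimerization of the α-aryl aldehyde: the para oxygen of 16 is capped as a MOM ether so only the ortho-quinone methide can form and its electrophilicity is tempered, both phenols of 11 are capped so it offers no competing O-nucleophile, the aldehyde rests as the cyclic lactol, and hydride is added before work-up.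

Step 12
Reactants: 20 6-[(2R)-2-[2,4-bis(methoxymethoxy)-3-prenylphenyl]-3-hydroxypropyl]-3-(methoxymethoxy)-2-prenylphenol
Product: 21 (3R)-3-[2,4-bis(methoxymethoxy)-3-prenylphenyl]-7-(methoxymethoxy)-8-prenyl-3,4-dihydro-2H-chromene
Conditions: PPh3, DIAD, THF, 0 °C → rt
Reagents that add atoms: none
Why: Intramolecular Mitsunobu etherification (6-exo-tet) between the only free phenol and the primary alcohol closes ring C at O1–C2, and C3 is not a reacting centre so its configuration should be retained.

Step 13
Reactants: 21 (3R)-3-[2,4-bis(methoxymethoxy)-3-prenylphenyl]-7-(methoxymethoxy)-8-prenyl-3,4-dihydro-2H-chromene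
Product: 22 Kanzonol X
Conditions: HCl (3 M aq), MeOH, rt → 40 °C
Reagents that add atoms: none
Why: Acid-catalysed methanolysis of the three aryl MOM acetals should free the phenols under the mild conditions commonly used for prenylated phenols, and the isoflavan core and C3 are inert to them.

**Compound list**

1 | resorcinol | Oc1cccc(O)c1 | starting material
2 | 1,3-bis(methoxymethoxy)benzene | COCOc1cccc(OCOC)c1 | intermediate
3 | prenyl bromide (1-bromo-3-methylbut-2-ene) | CC(C)=CCBr | starting material
4 | [2,6-bis(methoxymethoxy)phenyl]lithium | [Li]c1c(OCOC)cccc1OCOC | intermediate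
5 | 1,3-bis(methoxymethoxy)-2-(3-methylbut-2-en-1-yl)benzene | COCOc1cccc(OCOC)c1CC=C(C)C | intermediate
6 | [2,4-bis(methoxymethoxy)-3-(3-methylbut-2-en-1-yl)phenyl]lithium | [Li]c1ccc(OCOC)c(CC=C(C)C)c1OCOC | intermediate
7 | 2,4-bis(methoxymethoxy)-3-(3-methylbut-2-en-1-yl)benzaldehyde | O=Cc1ccc(OCOC)c(CC=C(C)C)c1OCOC | intermediate
8 | 1-ethenyl-2,4-bis(methoxymethoxy)-3-(3-methylbut-2-en-1-yl)benzene | C=Cc1ccc(OCOC)c(CC=C(C)C)c1OCOC | intermediate
9 | 9-{2-[2,4-bis(methoxymethoxy)-3-(3-methylbut-2-en-1-yl)phenyl]ethyl}-9-borabicyclo[3.3.1]nonane (alkylborane) | C1CC2CCCC(C1)B2CCc1ccc(OCOC)c(CC=C(C)C)c1OCOC | intermediate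
10 | 2-[2,4-bis(methoxymethoxy)-3-(3-methylbut-2-en-1-yl)phenyl]ethan-1-ol | OCCc1ccc(OCOC)c(CC=C(C)C)c1OCOC | intermediate
11 | 2-[2,4-bis(methoxymethoxy)-3-(3-methylbut-2-en-1-yl)phenyl]acetaldehyde | O=CCc1ccc(OCOC)c(CC=C(C)C)c1OCOC | intermediate
12 | 2,4-dihydroxy-3-(3-methylbut-2-en-1-yl)benzaldehyde | O=Cc1ccc(O)c(CC=C(C)C)c1O | intermediate
13 | 2-hydroxy-4-(methoxymethoxy)-3-(3-methylbut-2-en-1-yl)benzaldehyde | O=Cc1ccc(OCOC)c(CC=C(C)C)c1O | intermediate
14 | 6-(hydroxymethyl)-3-(methoxymethoxy)-2-(3-methylbut-2-en-1-yl)phenol | OCc1ccc(OCOC)c(CC=C(C)C)c1O | intermediate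
15 | sodium p-toluenesulfinate | Cc1ccc(cc1)S(=O)[O-].[Na+] | starting material
16 | 3-(methoxymethoxy)-2-(3-methylbut-2-en-1-yl)-6-[(4-methylbenzenesulfonyl)methyl]phenol | Cc1ccc(cc1)S(=O)(=O)Cc1ccc(OCOC)c(CC=C(C)C)c1O | intermediate
17 | 3-(methoxymethoxy)-2-(3-methylbut-2-en-1-yl)-6-methylidenecyclohexa-2,4-dien-1-one (ortho-quinone methide) | C=C1C=CC(OCOC)=C(CC=C(C)C)C1=O | intermediate
18 | (2R)-1-[(E)-2-[2,4-bis(methoxymethoxy)-3-(3-methylbut-2-en-1-yl)phenyl]ethenyl]-2-[diphenyl(trimethylsilyloxy)methyl]pyrrolidine (E-enamine) | C[Si](C)(C)OC(c1ccccc1)(c1ccccc1)[C@H]1CCCN1/C=C/c1ccc(OCOC)c(CC=C(C)C)c1OCOC | intermediate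
19 | (3R)-3-[2,4-bis(methoxymethoxy)-3-(3-methylbut-2-en-1-yl)phenyl]-7-(methoxymethoxy)-8-(3-methylbut-2-en-1-yl)-3,4-dihydro-2H-chromen-2-ol (lactol, both anomers at C2) | OC1Oc2c(CC=C(C)C)c(OCOC)ccc2C[C@@H]1c1ccc(OCOC)c(CC=C(C)C)c1OCOC | intermediate
20 | 6-[(2R)-2-[2,4-bis(methoxymethoxy)-3-(3-methylbut-2-en-1-yl)phenyl]-3-hydroxypropyl]-3-(methoxymethoxy)-2-(3-methylbut-2-en-1-yl)phenol | OC[C@H](Cc1ccc(OCOC)c(CC=C(C)C)c1O)c1ccc(OCOC)c(CC=C(C)C)c1OCOC | intermediate
21 | (3R)-3-[2,4-bis(methoxymethoxy)-3-(3-methylbut-2-en-1-yl)phenyl]-7-(methoxymethoxy)-8-(3-methylbut-2-en-1-yl)-3,4-dihydro-2H-chromene | CC(C)=CCc1c(OCOC)ccc([C@@H]2COc3c(ccc(OCOC)c3CC=C(C)C)C2)c1OCOC | intermediate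
22 | Kanzonol X, (3R)-3-[2,4-dihydroxy-3-(3-methylbut-2-en-1-yl)phenyl]-8-(3-methylbut-2-en-1-yl)-3,4-dihydro-2H-chromen-7-ol | CC(C)=CCc1c(O)ccc([C@@H]2COc3c(ccc(O)c3CC=C(C)C)C2)c1O | target

**Count and risks**

Total steps: 13. Longest linear sequence: 10 steps (1, 2, 3, 7, 8, 9, 10, 11, 12, 13); the ring B branch (steps 4, 5 and 6) leaves the main line at aldehyde 7 and rejoins at step 11.

Steps most likely to fail:

1. Step 11. The risks are erosion of enantiopurity through enolization or renewed enamine formation of the α-aryl aldehyde form of the lactol, imperfect facial selectivity with an unsubstituted methide, and oligomerization of the quinone methide. Fallback: setting out from 16 and 11, the annulation would be run with achiral pyrrolidine (20 mol %) and Na2CO3 in CH2Cl2 to give the racemic lactol F1, which would be isolated. F1 would then be hydrogenated under dynamic kinetic resolution with RuCl2[(S)-SDP][(R,R)-DACH] or its mirror image (SDP = 7,7'-bis(diphenylphosphino)-1,1'-spirobiindane, DACH = trans-1,2-diaminocyclohexane), KOt-Bu (in excess over the phenol), i-PrOH, H2. The base equilibrates the enantiomers of the open hydroxy aldehyde through its enolate while the chiral ruthenium hydride reduces one of them faster, and the prenyl alkenes are not reduced by this carbonyl-selective catalyst. The antipode of the complex would be chosen by a test run; the sequence returns to the route at diol 20.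

2. Step 10. The risks are acid-triggered self-alkylation of the electron-rich ring by the benzylic cation (oligomer formation) and partial loss of the MOM group. Fallback: setting out from aldehyde 13, reductive amination with Me2NH and NaBH(OAc)3 in ClCH2CH2Cl would give the Mannich base 6-[(dimethylamino)methyl]-3-(methoxymethoxy)-2-prenylphenol F2. N-Methylation with MeI in acetone would give the quaternary salt [2-hydroxy-4-(methoxymethoxy)-3-prenylphenyl]-N,N,N-trimethylmethanaminium iodide F3. Warming F3 with sodium p-toluenesulfinate 15 in MeCN/H2O should expel trimethylamine through the quinone methide under neutral conditions and let sulfinate add. This bypasses 14 and returns to the route at sulfone 16.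

3. Step 13. The risk is acid-promoted cyclization of a prenyl group onto a neighbouring free phenol (dimethylchroman formation) or hydration of the alkene during MOM cleavage. Fallback: setting out from 21, treatment with TMSOTf and 2,2'-bipyridyl in CH2Cl2 at 0 °C should exchange the aryl MOM ethers for silyl ethers without free Brønsted acid and give the tris(trimethylsilyl) ether of Kanzonol X F4. Mild methanolysis (K2CO3, MeOH, 0 °C) would then return to the route at target 22.

**Further compounds**

F1 | step 11 | racemic 3-[2,4-bis(methoxymethoxy)-3-(3-methylbut-2-en-1-yl)phenyl]-7-(methoxymethoxy)-8-(3-methylbut-2-en-1-yl)-3,4-dihydro-2H-chromen-2-ol | OC1Oc2c(CC=C(C)C)c(OCOC)ccc2CC1c1ccc(OCOC)c(CC=C(C)C)c1OCOC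
F2 | step 10 | 6-[(dimethylamino)methyl]-3-(methoxymethoxy)-2-(3-methylbut-2-en-1-yl)phenol | CN(C)Cc1ccc(OCOC)c(CC=C(C)C)c1O
F3 | step 10 | [2-hydroxy-4-(methoxymethoxy)-3-(3-methylbut-2-en-1-yl)phenyl]-N,N,N-trimethylmethanaminium iodide | C[N+](C)(C)Cc1ccc(OCOC)c(CC=C(C)C)c1O.[I-]
F4 | step 13 | (3R)-3-[3-(3-methylbut-2-en-1-yl)-2,4-bis(trimethylsilyloxy)phenyl]-8-(3-methylbut-2-en-1-yl)-7-(trimethylsilyloxy)-3,4-dihydro-2H-chromene | CC(C)=CCc1c(O[Si](C)(C)C)ccc([C@@H]2COc3c(ccc(O[Si](C)(C)C)c3CC=C(C)C)C2)c1O[Si](C)(C)C
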